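## Structural features

Bleochrin B (17) is a bibenzyl: ring A and ring B are joined by a CH2–CH2 bridge, and four 4-hydroxybenzyl groups hang from them through single CH2 links. Ring A is hexasubstituted: C1 carries the bridge, C2, C4 and C6 carry 4-hydroxybenzyl groups, C3 a hydroxyl and C5 a methoxy group, so C1 lies between two benzylated carbons. Ring B carries the bridge at C1', one 4-hydroxybenzyl group at the neighbouring C2' and a hydroxyl at C5', para to that benzyl group. There is no stereocentre and no fused or bridged ring, so no two stereocentres stand next to each other and nothing stereochemical has to be controlled. The fragile groups are the six phenols (electron-rich, easily oxidised, incompatible with organometallic reagents) and the diarylmethane CH2 groups on the oxygenated ring A, which can lose or shift a 4-hydroxybenzyl cation in strong acid. The real difficulty is ring A: six substituents in a fixed order, OH to be told apart from OMe, and a two-carbon bridge to be attached to a carbon flanked by two benzyl groups. The key step uses the fact that the bridge is a plain two-carbon link between ring A C1 and ring B C1'. A vinylboron unit supplies Cα and Cβ, ring A C1 enters as a migrating nucleophile (from a C1–Br bond) and ring B C1' as an electrophile (from a C1'–O triflate).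

## Logic of the disconnections

**17 to 16.** The six phenolic O–H bonds of 17 are traced back to six O–benzyl bonds in 16. Free phenols would not survive an aryllithium or a cationic palladium intermediate, and one kind of protecting group that leaves under neutral conditions keeps the end short. The gain is a single, uniform protection scheme. The demand is that the last step cleaves six aryl benzyl ethers without touching the methyl ether, the diarylmethane C–C bonds or the bridge.

**16 to 15.** One Cα–H bond of the bridge is exchanged for a Cα–B bond. This adds no skeletal simplification, but it installs the retron of a three-component coupling at the bridge. The demand on the forward step is replacement of boron by hydrogen at a crowded secondary benzylic carbon; the stereocentre at Cα vanishes there, so it never needs control.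

**15 to 6, 12 and 11.** The bonds C1–Cα and Cβ–C1' are cut, which divides 15 into two finished arenes and a two-carbon linchpin; this is the largest simplification of the route. Ring A C1 is the nucleophile (C–Br in 6), ring B C1' the electrophile (C–OTf in 11), and the regiochemistry on both rings is fixed before the coupling. The forward step must make the metallate shift win over direct transmetalation, with a migrating aryl that has two ortho substituents. Two provisions are built in. The bromide left by the bromine–lithium exchange is removed with a triflate salt, so that palladium stays cationic. The aryllithium 13 is trapped by 12 at low temperature, before it can take a proton from a diarylmethane CH2.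

**6 to 5.** The O–benzyl bond at ring A C3 is cut. The free phenol of 5 is what drives the next disconnection, and it must be masked before the organolithium step. The demand is O-alkylation of a phenol with two ortho substituents.

**5 to 2 and 4 (4 from 3).** The three bonds from the exocyclic CH2 carbons to the ipso carbons of the 4-oxyphenyl rings are cut at once. All three CH2 groups stand ortho or para to the phenol, so each can become the terminus of a quinone methide and accept one molecule of 4; 4 comes from 3 by magnesium insertion. Three aryl rings are removed in one operation. The demand is that the threefold elimination–addition runs to completion, which takes three molecules of 4 for the three C–C bonds and a fourth for the phenol O–H, and that it leaves the ring C–Br bond alone.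

**2 to 1.** The three ring C–CH2 bonds are cut. Every free position of 1 is ortho or para to both oxygen substituents, and the 1,3,5-pattern of Br, OH and OMe in 1 maps directly onto ring A C1, C3 and C5, so the OH/OMe distinction is bought with the starting material. The demand is exhaustive aminomethylation, including the two positions next to bromine.

**11 to 10 to 8 to 7.** The O–S bond, then the benzylic CH2 (back to C=O), then two O–benzyl bonds are cut. Commercial 7 already holds the ring B pattern: the hydroxyl ortho to the carbonyl becomes the C1' handle, the para hydroxyl is the C5' oxygen, and the ketone carbon becomes the CH2 on C2'. The demands are benzylation that spares the chelated ortho hydroxyl, a ketone deoxygenation that tolerates benzyl ethers (through 9), and a clean triflation.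

## Other disconnections considered

**Alternative 1:** The cut opens ring A at the C1–C2 bond and, behind it, unravels the ring into a chain. The resorcinol A1 is traced back to the acyclic allyl 2,4,6-tribenzyl-3,5,7-triketo ester A2, whose chain carbon 7 carries the ring B arylethyl group.
- Forward step: base would add the doubly activated chain carbon 2 to the carbon 7 ketone (a six-membered aldol closure) and water would be lost. Removal of the allyl group by a zerovalent palladium catalyst with an amine as allyl acceptor would let the ring carboxylate leave as CO2 and the ring aromatise to A1.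
- In its favour: ring A is built with all four carbon substituents in place, so no bond is made at a crowded aromatic carbon and no organolithium is needed. It also follows the polyketide logic by which bibenzyls arise in nature. On this structural point it is the better plan.
- Against it here: A2 is a mixture of diastereomers and enol forms that needs three C-benzylations of a polycarbonyl chain, with C- against O-alkylation and over-alkylation to manage. Chain carbon 2 is tertiary, so the aldol makes a quaternary centre reversibly and competes with Claisen-type closure of carbon 6 onto the ester and with pyranone formation. A1 has two equivalent ring A hydroxyls, each between two benzyl groups, so the methyl ether of 17 would come from a mono-methylation that is at best statistical.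
- Comparison: mechanistically the chosen coupling has one main competitor (direct transmetalation), the folding several. In step count the chosen plan (nine steps) should be clearly shorter, since A2 needs a long linear build and A1 still needs methylation and deprotection. The chosen plan also gets the OH/OMe distinction from 1, which this alternative cannot.

**Alternative 2:** The cut removes the three CH2–aryl bonds of the ring A 4-oxybenzyl groups at the stage of the complete bibenzyl. A3 is traced back to the ring A tris-Mannich phenol A4 and the Grignard reagent 4.
- Forward step: excess 4 would convert the magnesium phenoxide of A4, through three successive quinone methides, into A3.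
- In its favour: the bond-forming chemistry is the same as in steps 1 and 2 of the chosen route, so on mechanism the two plans are equal. The bridge is made while ring A C1 still has hydrogen neighbours, so ordinary olefination or alkyne chemistry would do and the untested crowded migrating group is avoided; here the alternative is the better one. A3 is one hydrogenolysis from 17, with no boron to remove and no ring A O-benzylation, so its end-game is also shorter.
- Against it here: the least predictable event, three C–C bonds formed in an increasingly crowded ring, is placed on the most advanced intermediate instead of on inexpensive 1. The aminomethylation must stay on ring A although ring B is also an alkoxy-activated arene, and two of the sites lie next to the arylethyl chain. The route is linear and carries ring B through every step.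
- Comparison: in overall step count the two plans are about equal. The chosen plan is preferred because it is convergent and tests the threefold arylation at step 2. Alternative 2 is the natural route to switch to if the crowded coupling cannot be made to work.

**Alternative 3:** The cut is a retro-Diels–Alder opening of ring B at C1'–C6' and C2'–C3'. The 4-aroylphenol A5 is traced back to the aryl ynone A6, which carries complete ring A on a CH2CH2 tether, and Danishefsky's diene A7.
- Forward step: the CH2 terminus of A7 would bond to the alkyne carbon remote from the carbonyl (the future C1') and the methoxy-bearing terminus to the carbonyl-bearing alkyne carbon (the future C2'). Loss of methanol and of the silyl group would aromatise the adduct to A5, with the hydroxyl para to the aroyl group.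
- In its favour: the ring B pattern follows from the polarity of diene and ynone, and the cycloaddition is a dependable reaction class with no hindered organometallic step in the ring-forming event. On reliability of the key event it is equal to or better than the chosen coupling. The diaryl ketone of A5 could be taken down to CH2 in the same hydrogenation that removes the benzyl ethers.
- Against it here: A6 already contains the bond between crowded ring A C1 and the bridge, so the central difficulty is moved into the preparation of A6, not removed. Several linear steps are spent on the hexasubstituted fragment to reach an ynone, and ring B is constructed although its pattern can be bought in 7.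
- Comparison: structurally it simplifies less than the chosen disconnection, which joins two finished arenes, and in step economy it should be longer. Its advantage is limited to the robustness of the cycloaddition itself.

Key step: step 7

Assumption: Cα of 15 is written without configuration and carried as a mixture; either enantiomer or the racemate of the ligand may be used, because this centre becomes CH2 in step 8.

## Route

Step 1
Reactants: 1 3-bromo-5-methoxyphenol
Product: 2 3-bromo-2,4,6-tris[(dimethylamino)methyl]-5-methoxyphenol
Conditions: Me2NH (40% aq, 6 equiv), HCHO (37% aq, 6 equiv), EtOH, 90 °C, sealed vessel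
Reagents that add atoms: formaldehyde C=O; dimethylamine CNC
Why: Mannich reaction: the iminium ion CH2=NMe2+ attacks C2, C4 and C6, each of which is ortho or para to both OH and OMe, so all three free positions are doubly activated and there is no regiochemical choice. Excess reagents and heat should drive the third substitution next to bromine, and the amine excess suppresses methylene-bridged by-products.

Step 2
Reactants: 2 3-bromo-2,4,6-tris[(dimethylamino)methyl]-5-methoxyphenol; 3 1-(benzyloxy)-4-bromobenzene
Product: 5 2,4,6-tris[4-(benzyloxy)benzyl]-3-bromo-5-methoxyphenol, via 4-(benzyloxy)phenylmagnesium bromide 4 (not isolated)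
Conditions: 3 (6 equiv), Mg (6.5 equiv), THF, reflux; then 2 (1 equiv) in toluene, THF distilled off, 100 °C; aq NH4Cl
Reagents that add atoms: 4-(benzyloxy)phenylmagnesium bromide Br[Mg]c1ccc(OCc2ccccc2)cc1
Why: Grignard formation by magnesium insertion into 3, then threefold substitution of a phenolic Mannich base by elimination–addition: the magnesium phenoxide of 2 expels dimethylamide from the ortho and para CH2NMe2 groups to give ortho- and para-quinone methide intermediates one after another, and each is captured by one molecule of 4 in a conjugate addition that re-forms the phenoxide. Per molecule of 2, three molecules of 4 deliver the three aryl groups of 5 and a fourth is spent on the phenol O–H, which is why 4 is made in excess from six equivalents of 3. The ring C–Br bond is inert to an aryl Grignard reagent without a transition-metal catalyst.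

Step 3
Reactants: 5 2,4,6-tris[4-(benzyloxy)benzyl]-3-bromo-5-methoxyphenol
Product: 6 1-(benzyloxy)-2,4,6-tris[4-(benzyloxy)benzyl]-3-bromo-5-methoxybenzene (ring A bromide)
Conditions: BnBr (1.5 equiv), K2CO3, DMF, 60 °C
Reagents that add atoms: benzyl bromide BrCc1ccccc1
Why: Williamson ether synthesis; the phenoxide of 5 has two ortho benzyl groups but should still alkylate with unhindered benzyl bromide in a dipolar aprotic solvent, and 5 has no other acidic or nucleophilic site.

Step 4
Reactants: 7 2,4,4'-trihydroxybenzophenone
Product: 8 [4-(benzyloxy)-2-hydroxyphenyl][4-(benzyloxy)phenyl]methanone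
Conditions: BnBr (2.1 equiv), K2CO3 (2.2 equiv), acetone, reflux
Reagents that add atoms: benzyl bromide BrCc1ccccc1
Why: Chemoselective Williamson etherification: the 2-hydroxyl is held in a six-membered hydrogen bond to the ketone and is much less nucleophilic, so about two equivalents of benzyl bromide with a weak base should alkylate only the 4- and 4'-hydroxyls.

Step 5
Reactants: 8 [4-(benzyloxy)-2-hydroxyphenyl][4-(benzyloxy)phenyl]methanone
Product: 10 5-(benzyloxy)-2-[4-(benzyloxy)benzyl]phenol, via aryl ethyl carbonate 9 (not isolated)
Conditions: ClCO2Et, Et3N, THF, 0 °C; then NaBH4, H2O, 0 °C to rt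
Reagents that add atoms: none
Why: Reductive deoxygenation of an ortho-hydroxyaryl ketone through its aryl carbonate: NaBH4 reduces the ketone, the carbonate is lost by acyl transfer and 1,4-elimination to an ortho-quinone methide intermediate, and a second hydride adds to the exocyclic carbon to leave CH2 and the free phenol. The medium is basic and free of hydrogen gas and strong acid, so both benzyl ethers should survive.

Step 6
Reactants: 10 5-(benzyloxy)-2-[4-(benzyloxy)benzyl]phenol
Product: 11 5-(benzyloxy)-2-[4-(benzyloxy)benzyl]phenyl trifluoromethanesulfonate (ring B triflate)
Conditions: Tf2O (1.2 equiv), pyridine, CH2Cl2, 0 °C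
Reagents that add atoms: triflic anhydride O=S(=O)(OS(=O)(=O)C(F)(F)F)C(F)(F)F
Why: O-Sulfonylation of a phenol; the phenol is the only nucleophilic site of 10, and the aryl triflate fixes ring B C1' as the electrophilic carbon.

Step 7
Reactants: 6 1-(benzyloxy)-2,4,6-tris[4-(benzyloxy)benzyl]-3-bromo-5-methoxybenzene; 12 vinylboronic acid pinacol ester; 11 5-(benzyloxy)-2-[4-(benzyloxy)benzyl]phenyl trifluoromethanesulfonate
Product: 15 Cα pinacol boronate of hexa-O-benzyl bleochrin B (bridge = ring A–CH(Bpin)–CH2–ring B; configuration at Cα undefined), via ring A aryllithium 13 (not isolated), via lithium vinylboronate complex 14 (not isolated)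
Conditions: 6 (1.25 equiv), t-BuLi (2.5 equiv), THF/Et2O, −78 °C; 12 (1.25 equiv), −78 °C to rt; solvent exchange to THF; KOTf (2 equiv), 11 (1.0 equiv), Pd(OAc)2 (3 mol %), MandyPhos (1,1'-bis(diphenylphosphino)-2,2'-bis[α-(dimethylamino)benzyl]ferrocene, 3.6 mol %), 60 °C
Reagents that add atoms: none
Why: Bromine–lithium exchange on 6 (two equivalents of t-BuLi, the second destroying t-BuBr) gives aryllithium 13, which is trapped at −78 °C by the empty boron orbital of 12 to give the four-coordinate boronate 14 before it can abstract a diarylmethane proton; KOTf removes the bromide as KBr so that palladium stays cationic. Zerovalent palladium formed from Pd(OAc)2 and the bisphosphine inserts into the C1'–OTf bond of 11; the cationic divalent arylpalladium binds the vinyl group of 14 and triggers a 1,2-shift of the ring A aryl from boron to Cα, anti to palladium, which forms C1–Cα and a Cβ–Pd bond, and reductive elimination then forms Cβ–C1' and returns zerovalent palladium. The closest known reaction type is the palladium-catalysed conjunctive cross-coupling of aryl(vinyl)boronate complexes with aryl triflates; the migrating aryl with two ortho substituents is the untested point. No ring is closed. The one new stereocentre, Cα, is set in the migration step under the influence of the ligand only; no use is made of it, it is written without configuration and it is erased in step 8. The selectivity needed is metallate shift over Suzuki-type transfer of the vinyl or aryl group from boron to palladium; it should be secured by the halide-free cationic palladium with a wide-bite-angle bisphosphine, by the triflate leaving group and by the poor transfer ability of the crowded ring A aryl. Regiochemistry on both rings is fixed beforehand by the positions of Br in 6 and OTf in 11, and the ethers and diarylmethane groups are spectators.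

Step 8
Reactants: 15 Cα pinacol boronate of hexa-O-benzyl bleochrin B
Product: 16 hexa-O-benzyl bleochrin B
Conditions: Bu4NF·3H2O (3 equiv), toluene, 80 °C
Reagents that add atoms: none
Why: Fluoride-promoted protodeboronation of a benzylic pinacol boronate: fluoride adds to boron and the C–B bond of the fluoroboronate is cleaved with proton delivery from the water of hydration, helped by the benzylic position next to ring A. The stereocentre disappears, and the ethers are inert to fluoride.

Step 9
Reactants: 16 hexa-O-benzyl bleochrin B
Product: 17 bleochrin B
Conditions: H2 (1 atm), 10% Pd/C, THF/MeOH, rt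
Reagents that add atoms: none
Why: Catalytic hydrogenolysis of six aryl benzyl ethers over Pd/C under neutral conditions; the methyl ether, the diarylmethane C–C bonds and the bridge should not be cleaved at room temperature and one atmosphere, so 17 is released without acid or base.

## Compound list

1 | 3-bromo-5-methoxyphenol | COc1cc(O)cc(Br)c1 | starting material
2 | 3-bromo-2,4,6-tris[(dimethylamino)methyl]-5-methoxyphenol | COc1c(CN(C)C)c(O)c(CN(C)C)c(Br)c1CN(C)C | intermediate
3 | 1-(benzyloxy)-4-bromobenzene | Brc1ccc(OCc2ccccc2)cc1 | starting material
4 | 4-(benzyloxy)phenylmagnesium bromide | Br[Mg]c1ccc(OCc2ccccc2)cc1 | intermediate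
5 | 2,4,6-tris[4-(benzyloxy)benzyl]-3-bromo-5-methoxyphenol | COc1c(Cc2ccc(OCc3ccccc3)cc2)c(O)c(Cc2ccc(OCc3ccccc3)cc2)c(Br)c1Cc1ccc(OCc2ccccc2)cc1 | intermediate
6 | 1-(benzyloxy)-2,4,6-tris[4-(benzyloxy)benzyl]-3-bromo-5-methoxybenzene (ring A bromide) | COc1c(Cc2ccc(OCc3ccccc3)cc2)c(OCc2ccccc2)c(Cc2ccc(OCc3ccccc3)cc2)c(Br)c1Cc1ccc(OCc2ccccc2)cc1 | intermediate
7 | 2,4,4'-trihydroxybenzophenone | O=C(c1ccc(O)cc1)c1ccc(O)cc1O | starting material
8 | [4-(benzyloxy)-2-hydroxyphenyl][4-(benzyloxy)phenyl]methanone | O=C(c1ccc(OCc2ccccc2)cc1)c1ccc(OCc2ccccc2)cc1O | intermediate
9 | 5-(benzyloxy)-2-[4-(benzyloxy)benzoyl]phenyl ethyl carbonate | CCOC(=O)Oc1cc(OCc2ccccc2)ccc1C(=O)c1ccc(OCc2ccccc2)cc1 | intermediate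
10 | 5-(benzyloxy)-2-[4-(benzyloxy)benzyl]phenol | Oc1cc(OCc2ccccc2)ccc1Cc1ccc(OCc2ccccc2)cc1 | intermediate
11 | 5-(benzyloxy)-2-[4-(benzyloxy)benzyl]phenyl trifluoromethanesulfonate (ring B triflate) | O=S(=O)(Oc1cc(OCc2ccccc2)ccc1Cc1ccc(OCc2ccccc2)cc1)C(F)(F)F | intermediate
12 | vinylboronic acid pinacol ester | C=CB1OC(C)(C)C(C)(C)O1 | starting material
13 | ring A aryllithium: {3-(benzyloxy)-2,4,6-tris[4-(benzyloxy)benzyl]-5-methoxyphenyl}lithium | COc1c(Cc2ccc(OCc3ccccc3)cc2)c(OCc2ccccc2)c(Cc2ccc(OCc3ccccc3)cc2)c([Li])c1Cc1ccc(OCc2ccccc2)cc1 | intermediate
14 | lithium [ring A aryl](vinyl)(pinacolato)borate | [Li+].C=C[B-]1(c2c(Cc3ccc(OCc4ccccc4)cc3)c(OC)c(Cc3ccc(OCc4ccccc4)cc3)c(OCc3ccccc3)c2Cc2ccc(OCc3ccccc3)cc2)OC(C)(C)C(C)(C)O1 | intermediate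
15 | Cα pinacol boronate of hexa-O-benzyl bleochrin B (ring A–CH(Bpin)–CH2–ring B, Cα configuration undefined) | COc1c(Cc2ccc(OCc3ccccc3)cc2)c(OCc2ccccc2)c(Cc2ccc(OCc3ccccc3)cc2)c(C(Cc2cc(OCc3ccccc3)ccc2Cc2ccc(OCc3ccccc3)cc2)B2OC(C)(C)C(C)(C)O2)c1Cc1ccc(OCc2ccccc2)cc1 | intermediate
16 | hexa-O-benzyl bleochrin B | COc1c(Cc2ccc(OCc3ccccc3)cc2)c(OCc2ccccc2)c(Cc2ccc(OCc3ccccc3)cc2)c(CCc2cc(OCc3ccccc3)ccc2Cc2ccc(OCc3ccccc3)cc2)c1Cc1ccc(OCc2ccccc2)cc1 | intermediate
17 | bleochrin B (achiral) | COc1c(Cc2ccc(O)cc2)c(O)c(Cc2ccc(O)cc2)c(CCc2cc(O)ccc2Cc2ccc(O)cc2)c1Cc1ccc(O)cc1 | target

## Step count and least certain steps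

Total: 9 steps (the Grignard reagent 4 is made and used within step 2). Longest linear sequence: 6 steps (1 → 2 → 5 → 6 → 15 → 16 → 17, steps 1, 2, 3, 7, 8, 9; the ring B branch through steps 4, 5, 6, 7, 8, 9 is equally long).

**Step 7 (key step).**
- Risk: formation of 14 may be incomplete because the aryllithium is flanked by two benzyl groups, and 13 may be quenched by proton transfer from a diarylmethane CH2. The crowded boronate may bind palladium poorly, so that vinyl transfer to palladium (Suzuki-type coupling) overtakes the metallate shift. Residual bromide may convert the cationic palladium into a neutral, less selective complex.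
- Fallback: it sets out from 11 and 6 and returns at 16. Suzuki–Miyaura vinylation of 11 with potassium vinyltrifluoroborate (PdCl2(dppf), Cs2CO3, THF/H2O) should give the styrene 4-(benzyloxy)-1-[4-(benzyloxy)benzyl]-2-vinylbenzene F1. Anti-Markovnikov hydroboration with 9-borabicyclo[3.3.1]nonane would give the primary alkylborane 9-{2-[5-(benzyloxy)-2-(4-(benzyloxy)benzyl)phenyl]ethyl}-9-borabicyclo[3.3.1]nonane F2. This is coupled in the same flask with 6 (Pd(OAc)2, SPhos, K3PO4, THF/H2O, 65 °C; B-alkyl Suzuki–Miyaura coupling) to give 16 directly, so step 8 is not needed.

**Step 2.**
- Risk: the threefold substitution may stall after one or two arylations, most likely at the para CH2NMe2 group between Br and OMe, because loss of magnesium amide needs heat. Quinone methides may also be captured by phenoxide of another molecule and oligomerise.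
- Fallback: it sets out from 2 and returns at 5. Exhaustive N-methylation with MeI (MeCN, rt) would give the tris(trimethylammonium) salt 3-bromo-5-methoxy-2,4,6-tris[(trimethylammonio)methyl]phenol triiodide F3. Trimethylamine is a far better leaving group, so the quinone methides should form from the phenoxide at 0 °C to rt on treatment with excess 4 in THF, giving 5.

**Step 8.**
- Risk: C–B cleavage may be sluggish because ring A is twisted out of conjugation and electron-rich, and so stabilises negative charge at Cα poorly. Adventitious oxygen may cause partial oxidation of the boronate at the higher temperature.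
- Fallback: it sets out from 15 and returns at 17. Oxidation with NaBO3·4H2O (THF/H2O, rt) should give the benzylic alcohol 1-[ring A aryl]-2-[ring B aryl]ethanol F4. Syn-dehydration with the Burgess reagent (toluene, 80 °C) would give the (E)-stilbene hexa-O-benzyl-α,β-didehydrobleochrin B F5. One hydrogenation over Pd/C (H2, THF/MeOH) then saturates the alkene and cleaves the six benzyl ethers, giving 17 and replacing steps 8 and 9.

**Step 1.**
- Risk: aminomethylation may stop at the bis stage because the last position lies between bromine and an oxygen substituent. Condensation of a Mannich base with a second phenol may give methylene-bridged dimers.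
- Fallback: it sets out from 1 and returns at 5, bypassing 2. Acid-catalysed threefold Friedel–Crafts benzylation of 1 with 4-(benzyloxy)benzyl alcohol (3.5 equiv, Bi(OTf)3 cat., 1,2-dichloroethane, rt to 50 °C) would give 5; it makes no new compound (F0). Its own weakness is self-condensation of the benzyl alcohol, which is why it is the reserve and not the first choice.

## Further compounds

F1 | step 7 | 4-(benzyloxy)-1-[4-(benzyloxy)benzyl]-2-vinylbenzene | C=Cc1cc(OCc2ccccc2)ccc1Cc1ccc(OCc2ccccc2)cc1
F2 | step 7 | 9-{2-[5-(benzyloxy)-2-(4-(benzyloxy)benzyl)phenyl]ethyl}-9-borabicyclo[3.3.1]nonane | C1CCC2CCCC1B2CCc1cc(OCc2ccccc2)ccc1Cc1ccc(OCc2ccccc2)cc1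
F3 | step 2 | 3-bromo-5-methoxy-2,4,6-tris[(trimethylammonio)methyl]phenol triiodide | COc1c(C[N+](C)(C)C)c(O)c(C[N+](C)(C)C)c(Br)c1C[N+](C)(C)C.[I-].[I-].[I-]
F4 | step 8 | 1-{3-(benzyloxy)-2,4,6-tris[4-(benzyloxy)benzyl]-5-methoxyphenyl}-2-{5-(benzyloxy)-2-[4-(benzyloxy)benzyl]phenyl}ethanol (configuration undefined) | COc1c(Cc2ccc(OCc3ccccc3)cc2)c(OCc2ccccc2)c(Cc2ccc(OCc3ccccc3)cc2)c(C(O)Cc2cc(OCc3ccccc3)ccc2Cc2ccc(OCc3ccccc3)cc2)c1Cc1ccc(OCc2ccccc2)cc1
F5 | step 8 | (E)-stilbene analogue of hexa-O-benzyl bleochrin B (bridge CH=CH) | COc1c(Cc2ccc(OCc3ccccc3)cc2)c(OCc2ccccc2)c(Cc2ccc(OCc3ccccc3)cc2)c(/C=C/c2cc(OCc3ccccc3)ccc2Cc2ccc(OCc3ccccc3)cc2)c1Cc1ccc(OCc2ccccc2)cc1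
F0 | step 1 | none | none
A1 | alternative 1 | 2,4,6-tris[4-(benzyloxy)benzyl]-5-{2-[5-(benzyloxy)-2-(4-(benzyloxy)benzyl)phenyl]ethyl}resorcinol | Oc1c(Cc2ccc(OCc3ccccc3)cc2)c(O)c(Cc2ccc(OCc3ccccc3)cc2)c(CCc2cc(OCc3ccccc3)ccc2Cc2ccc(OCc3ccccc3)cc2)c1Cc1ccc(OCc2ccccc2)cc1
A2 | alternative 1 | allyl 2,4,6-tris[4-(benzyloxy)benzyl]-9-{5-(benzyloxy)-2-[4-(benzyloxy)benzyl]phenyl}-3,5,7-trioxononanoate (mixture of diastereomers and enol forms) | C=CCOC(=O)C(Cc1ccc(OCc2ccccc2)cc1)C(=O)C(Cc1ccc(OCc2ccccc2)cc1)C(=O)C(Cc1ccc(OCc2ccccc2)cc1)C(=O)CCc1cc(OCc2ccccc2)ccc1Cc1ccc(OCc2ccccc2)cc1
A3 | alternative 2 | bleochrin B penta-O-benzyl ether with free ring A phenol | COc1c(Cc2ccc(OCc3ccccc3)cc2)c(O)c(Cc2ccc(OCc3ccccc3)cc2)c(CCc2cc(OCc3ccccc3)ccc2Cc2ccc(OCc3ccccc3)cc2)c1Cc1ccc(OCc2ccccc2)cc1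
A4 | alternative 2 | 3-{2-[5-(benzyloxy)-2-(4-(benzyloxy)benzyl)phenyl]ethyl}-2,4,6-tris[(dimethylamino)methyl]-5-methoxyphenol | COc1c(CN(C)C)c(O)c(CN(C)C)c(CCc2cc(OCc3ccccc3)ccc2Cc2ccc(OCc3ccccc3)cc2)c1CN(C)C
A5 | alternative 3 | ring B 4-aroylphenol joined to protected ring A | COc1c(Cc2ccc(OCc3ccccc3)cc2)c(OCc2ccccc2)c(Cc2ccc(OCc3ccccc3)cc2)c(CCc2cc(O)ccc2C(=O)c2ccc(OCc3ccccc3)cc2)c1Cc1ccc(OCc2ccccc2)cc1
A6 | alternative 3 | 5-{3-(benzyloxy)-2,4,6-tris[4-(benzyloxy)benzyl]-5-methoxyphenyl}-1-[4-(benzyloxy)phenyl]pent-2-yn-1-one | COc1c(Cc2ccc(OCc3ccccc3)cc2)c(OCc2ccccc2)c(Cc2ccc(OCc3ccccc3)cc2)c(CCC#CC(=O)c2ccc(OCc3ccccc3)cc2)c1Cc1ccc(OCc2ccccc2)cc1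
A7 | alternative 3 | Danishefsky's diene, (E)-1-methoxy-3-(trimethylsilyloxy)buta-1,3-diene | CO/C=C/C(=C)O[Si](C)(C)C
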